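**Retrosynthetic overview**
1. Kanzonol X (15) ⇐ its tris-MOM ether 14 by acetal cleavage.
2. 14 ⇐ open-chain alcohol 11: the C3–aryl and C4–C4a bonds are made together by a cationic 1,2-aryl shift of ring B through a phenonium ion, ended by Friedel–Crafts attack of ring A; the carbinol centre of 11 is inverted into C3.
3. 11 ⇐ ring B aryllithium 8 + (R)-epichlorohydrin 7 + ring A phenol 6 (three-component union; 7 carries the chirality).
4. 6 and 8 ⇐ one arene 5 ⇐ resorcinol 1 + prenyl bromide 3, by directed ortho-metalation of bis-MOM ether 2.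
5. Ring order: rings A and B come preformed from resorcinol; the pyran ring C is the only ring built, in the aryl-shift step.

Assumption: (R)-epichlorohydrin is used as bought in high enantiomeric purity. Abbreviations: MOM = CH2OCH3, OMOM = OCH2OCH3, prenyl = 3-methylbut-2-en-1-yl, TIPS = Si(i-Pr)3.

**Route**

Step 1
Reactants: 1 resorcinol
Product: 2 1,3-bis(OMOM)benzene
Conditions: NaH (2.4 equiv), DMF, 0 °C; MOMCl (2.4 equiv), 0 °C → rt
Reagents that add atoms: chloromethyl methyl ether (MOMCl), COCCl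
Why: Williamson-type O-alkylation of both phenoxides (MOM protection); no stereocentre is involved.

Step 2
Reactants: 2 1,3-bis(OMOM)benzene; 3 prenyl bromide
Product: 5 1,3-bis(OMOM)-2-prenylbenzene, via aryllithium 4 (not isolated)
Conditions: n-BuLi (1.1 equiv), THF, 0 °C → rt, 1 h; CuI (10 mol %), 3 (1.2 equiv), −78 °C → rt
Reagents that add atoms: none
Why: Directed ortho-metalation removes the ring hydrogen flanked by both OMOM groups, and copper-assisted SN2 allylation of aryllithium 4 by the primary allylic bromide gives the 2-prenyl arene.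

Step 3
Reactants: 5 1,3-bis(OMOM)-2-prenylbenzene
Product: 6 3-(OMOM)-2-prenylphenol
Conditions: HCl (0.2 M in MeOH), 35 °C, stopped at ca. 60 % conversion; recovered 5 recycled
Reagents that add atoms: none
Why: Acid-catalysed acetal methanolysis; the two MOM groups are equivalent, so partial conversion gives the single mono-phenol 6 (statistical, ca. 45 %), and the dilute acid is too weak to cyclize the ortho-prenylphenol.

Step 4
Reactants: 5 1,3-bis(OMOM)-2-prenylbenzene; 7 (R)-epichlorohydrin; 6 3-(OMOM)-2-prenylphenol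
Product: 11 (2R)-1-[2,4-bis(OMOM)-3-prenylphenyl]-3-[3-(OMOM)-2-prenylphenoxy]propan-2-ol, via aryllithium 8 (not isolated), via chlorohydrin 9 (not isolated), via epoxide 10 (not isolated)
Conditions: 5 (1.05 equiv), n-BuLi, THF, 0 °C, 1.5 h; −78 °C, 7 (1.0 equiv), BF3·OEt2 (1.1 equiv), 1 h; then 6 (1.2 equiv), K2CO3 (4 equiv), EtOH–H2O, 75 °C, 12 h
Reagents that add atoms: none
Why: Directed ortho-metalation of 5 next to an OMOM group, BF3-promoted SN2 opening of the epoxide of 7 at its CH2 terminus, base closure of chlorohydrin 9 to epoxide 10 and phenoxide opening of 10 again at CH2 (epoxide aryloxylation); no bond to the stereocentre is broken, so the configuration of 7 is carried into (2R)-11.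

Step 5
Reactants: 11 (2R)-1-[2,4-bis(OMOM)-3-prenylphenyl]-3-[3-(OMOM)-2-prenylphenoxy]propan-2-ol
Product: 14 (3R)-7-(OMOM)-3-[2,4-bis(OMOM)-3-prenylphenyl]-8-prenylchromane, via triflate 12 (not isolated), via phenonium ion 13 (not isolated)
Conditions: (CF3SO2)2O (1.15 equiv), 2,6-di-tert-butyl-4-methylpyridine (2.5 equiv), CH2Cl2 (0.01 M), −78 °C → −20 °C
Reagents that add atoms: none
Why: Proposed new method: a triflate-triggered aryl-shift cyclization in which secondary triflate 12 ionizes with anchimeric assistance from the 2,4-dialkoxyphenyl ring B (backside ipso attack, inversion at the carbinol carbon) to give bridged phenonium ion 13, which the electron-rich ring A (carbon para to its OMOM and ortho to the ether oxygen) opens at the primary cyclopropane carbon in a favoured 6-(enolendo) Friedel–Crafts closure (attack at the secondary carbon would be a disfavoured 5-(enolendo) closure next to the electron-withdrawing aryloxymethyl group), so ring B lands on C3 by a net cationic 1,2-aryl shift of the Wagner–Meerwein type, ring C closes, and (2R)-11 is converted stereospecifically into (3R)-14; the closest known reaction types are the anchimerically assisted solvolysis of β-arylalkyl sulfonates through phenonium ions with arene capture and the Friedel–Crafts cycloalkylation of 3-aryloxypropyl electrophiles to chromans.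

Step 6
Reactants: 14 (3R)-7-(OMOM)-3-[2,4-bis(OMOM)-3-prenylphenyl]-8-prenylchromane
Product: 15 Kanzonol X
Conditions: HCl (3 M aq.)–MeOH (1:10), 45 °C, 3 h, argon
Reagents that add atoms: none
Why: Acid-catalysed acetal methanolysis of the three aryl MOM ethers under conditions mild enough to leave both ortho-prenylphenol units uncyclized; C3 is neither acidic nor ionizable here, so (3R) is kept.

**Compound list**
1 | resorcinol (benzene-1,3-diol) | Oc1cccc(O)c1 | starting material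
2 | 1,3-bis(OMOM)benzene | COCOc1cccc(OCOC)c1 | intermediate
3 | prenyl bromide (1-bromo-3-methylbut-2-ene) | CC(C)=CCBr | starting material
4 | [2,6-bis(OMOM)phenyl]lithium | [Li]c1c(OCOC)cccc1OCOC | intermediate
5 | 1,3-bis(OMOM)-2-prenylbenzene | COCOc1cccc(OCOC)c1CC=C(C)C | intermediate
6 | 3-(OMOM)-2-prenylphenol | COCOc1cccc(O)c1CC=C(C)C | intermediate
7 | (R)-epichlorohydrin, (2R)-2-(chloromethyl)oxirane | ClC[C@H]1CO1 | starting material
8 | [2,4-bis(OMOM)-3-prenylphenyl]lithium | [Li]c1ccc(OCOC)c(CC=C(C)C)c1OCOC | intermediate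
9 | (2R)-1-chloro-3-[2,4-bis(OMOM)-3-prenylphenyl]propan-2-ol | ClC[C@H](O)Cc1ccc(OCOC)c(CC=C(C)C)c1OCOC | intermediate
10 | (2R)-2-{[2,4-bis(OMOM)-3-prenylphenyl]methyl}oxirane | C1[C@H](O1)Cc2ccc(OCOC)c(CC=C(C)C)c2OCOC | intermediate
11 | (2R)-1-[2,4-bis(OMOM)-3-prenylphenyl]-3-[3-(OMOM)-2-prenylphenoxy]propan-2-ol | COCOc1cccc(OC[C@H](O)Cc2ccc(OCOC)c(CC=C(C)C)c2OCOC)c1CC=C(C)C | intermediate
12 | (2R)-1-[2,4-bis(OMOM)-3-prenylphenyl]-3-[3-(OMOM)-2-prenylphenoxy]propan-2-yl trifluoromethanesulfonate | COCOc1cccc(OC[C@H](OS(=O)(=O)C(F)(F)F)Cc2ccc(OCOC)c(CC=C(C)C)c2OCOC)c1CC=C(C)C | intermediate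
13 | phenonium ion: (1R)-1-{[3-(OMOM)-2-prenylphenoxy]methyl}-4,6-bis(OMOM)-5-prenylspiro[2.5]octa-4,7-dien-6-ylium, both spiro epimers, drawn as the para-oxocarbenium form | COCOc1cccc(OC[C@@H]2CC23C(OCOC)=C(CC=C(C)C)C(=[O+]COC)C=C3)c1CC=C(C)C | intermediate
14 | (3R)-7-(OMOM)-3-[2,4-bis(OMOM)-3-prenylphenyl]-8-prenylchromane | CC(C)=CCc1c(OCOC)ccc([C@@H]2COc3c(ccc(OCOC)c3CC=C(C)C)C2)c1OCOC | intermediate
15 | Kanzonol X, 4-[(3R)-7-hydroxy-8-prenyl-3,4-dihydro-2H-chromen-3-yl]-2-prenylbenzene-1,3-diol | CC(C)=CCc1c(O)ccc([C@@H]2COc3c(ccc(O)c3CC=C(C)C)C2)c1O | target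

**Count**
Total steps: 6. Longest linear sequence: 6 steps (1 → 2 → 5 → 6 → 11 → 14 → 15); the ring B arm (5 → 8) joins in step 4.

**Steps most likely to fail, with fallbacks**

Step 5 (aryl-shift cyclization). The risks are participation of the ortho-OMOM oxygen of ring B (giving a dihydrobenzofuran with loss of MOM) and closure at the secondary carbon. The fallback uses known chemistry: auxiliary-controlled enolate benzylation, then Mitsunobu etherification. It sets out from 6 and from aryllithium 8 (made from 5 as in step 4) and comes back at 14.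

Ring B piece: 8 is opened onto ethylene oxide (BF3·OEt2, THF, −78 °C) to give 2-[2,4-bis(OMOM)-3-prenylphenyl]ethan-1-ol F1. This is oxidized (TEMPO cat., PhI(OAc)2, MeCN–H2O) to [2,4-bis(OMOM)-3-prenylphenyl]acetic acid F2. The pivaloyl mixed anhydride of F2 is joined to lithiated (4R)-4-benzyl-1,3-oxazolidin-2-one to give (4R)-4-benzyl-3-{[2,4-bis(OMOM)-3-prenylphenyl]acetyl}-1,3-oxazolidin-2-one F3.

Ring A piece: 6 is ortho-formylated (MgCl2, Et3N, paraformaldehyde, MeCN, reflux) to 2-hydroxy-4-(OMOM)-3-prenylbenzaldehyde F4. It is silylated (i-Pr3SiCl, imidazole, DMF) to 4-(OMOM)-3-prenyl-2-(TIPS-oxy)benzaldehyde F5, reduced (NaBH4, MeOH, 0 °C) to [4-(OMOM)-3-prenyl-2-(TIPS-oxy)phenyl]methanol F6, and converted (CBr4, PPh3, CH2Cl2) into 1-(bromomethyl)-4-(OMOM)-3-prenyl-2-(TIPS-oxy)benzene F7.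

Union and ring closure: the sodium enolate of F3 (NaN(SiMe3)2, THF, −78 °C) is benzylated by F7 on the face opposite the auxiliary benzyl group. This gives (4R)-4-benzyl-3-{(2R)-2-[2,4-bis(OMOM)-3-prenylphenyl]-3-[4-(OMOM)-3-prenyl-2-(TIPS-oxy)phenyl]propanoyl}-1,3-oxazolidin-2-one F8. LiBH4 removes the auxiliary to give (2R)-2-[2,4-bis(OMOM)-3-prenylphenyl]-3-[4-(OMOM)-3-prenyl-2-(TIPS-oxy)phenyl]propan-1-ol F9. Bu4NF frees the ring A phenol to give 6-{(2R)-2-[2,4-bis(OMOM)-3-prenylphenyl]-3-hydroxypropyl}-3-(OMOM)-2-prenylphenol F10. Mitsunobu closure (PPh3, diisopropyl azodicarboxylate, THF) of that phenol onto the primary alcohol gives 14.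

Step 4 (one-pot three-component union). The risk lies in the telescoped base stage: boron and lithium salts are present, and the in-situ epoxide can be lost to solvolysis. The fallback reverses the order of bond formation and isolates the epoxide partner. It sets out from 6 and comes back at 11. Mitsunobu reaction of 6 with (S)-glycidol (PPh3, diisopropyl azodicarboxylate, THF, 0 °C → rt) gives (2R)-2-{[3-(OMOM)-2-prenylphenoxy]methyl}oxirane F11, which is purified. F11 is then opened at its CH2 terminus by aryllithium 8 with BF3·OEt2 (THF, −78 °C) to give 11.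

Step 6 (global MOM removal). The risk is acid-induced cyclization of the ortho-prenylphenols to 2,2-dimethylchromans. The fallback avoids Brønsted acid by exchanging the acetals for silyl ethers. It sets out from 14 and comes back at 15. Me3SiOTf with 2,2'-bipyridyl (CH2Cl2, 0 °C) converts the three aryl MOM ethers into the tris(trimethylsilyl) ether of Kanzonol X F12, which K2CO3 in MeOH at 0 °C cleaves to 15.

**Further compounds**
F1 | step 5 | 2-[2,4-bis(OMOM)-3-prenylphenyl]ethan-1-ol | OCCc1ccc(OCOC)c(CC=C(C)C)c1OCOC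
F2 | step 5 | [2,4-bis(OMOM)-3-prenylphenyl]acetic acid | OC(=O)Cc1ccc(OCOC)c(CC=C(C)C)c1OCOC
F3 | step 5 | (4R)-4-benzyl-3-{[2,4-bis(OMOM)-3-prenylphenyl]acetyl}-1,3-oxazolidin-2-one | O=C1N(C(=O)Cc2ccc(OCOC)c(CC=C(C)C)c2OCOC)[C@H](Cc2ccccc2)CO1
F4 | step 5 | 2-hydroxy-4-(OMOM)-3-prenylbenzaldehyde | O=Cc1ccc(OCOC)c(CC=C(C)C)c1O
F5 | step 5 | 4-(OMOM)-3-prenyl-2-(TIPS-oxy)benzaldehyde | O=Cc1ccc(OCOC)c(CC=C(C)C)c1O[Si](C(C)C)(C(C)C)C(C)C
F6 | step 5 | [4-(OMOM)-3-prenyl-2-(TIPS-oxy)phenyl]methanol | OCc1ccc(OCOC)c(CC=C(C)C)c1O[Si](C(C)C)(C(C)C)C(C)C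
F7 | step 5 | 1-(bromomethyl)-4-(OMOM)-3-prenyl-2-(TIPS-oxy)benzene | BrCc1ccc(OCOC)c(CC=C(C)C)c1O[Si](C(C)C)(C(C)C)C(C)C
F8 | step 5 | (4R)-4-benzyl-3-{(2R)-2-[2,4-bis(OMOM)-3-prenylphenyl]-3-[4-(OMOM)-3-prenyl-2-(TIPS-oxy)phenyl]propanoyl}-1,3-oxazolidin-2-one | O=C1N(C(=O)[C@H](Cc2ccc(OCOC)c(CC=C(C)C)c2O[Si](C(C)C)(C(C)C)C(C)C)c2ccc(OCOC)c(CC=C(C)C)c2OCOC)[C@H](Cc2ccccc2)CO1
F9 | step 5 | (2R)-2-[2,4-bis(OMOM)-3-prenylphenyl]-3-[4-(OMOM)-3-prenyl-2-(TIPS-oxy)phenyl]propan-1-ol | OC[C@H](Cc1ccc(OCOC)c(CC=C(C)C)c1O[Si](C(C)C)(C(C)C)C(C)C)c1ccc(OCOC)c(CC=C(C)C)c1OCOC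
F10 | step 5 | 6-{(2R)-2-[2,4-bis(OMOM)-3-prenylphenyl]-3-hydroxypropyl}-3-(OMOM)-2-prenylphenol | OC[C@H](Cc1ccc(OCOC)c(CC=C(C)C)c1O)c1ccc(OCOC)c(CC=C(C)C)c1OCOC
F11 | step 4 | (2R)-2-{[3-(OMOM)-2-prenylphenoxy]methyl}oxirane | COCOc1cccc(OC[C@H]2CO2)c1CC=C(C)C
F12 | step 6 | tris(trimethylsilyl) ether of Kanzonol X, (3R)-7-(trimethylsilyloxy)-3-[2,4-bis(trimethylsilyloxy)-3-prenylphenyl]-8-prenylchromane | CC(C)=CCc1c(O[Si](C)(C)C)ccc([C@@H]2COc3c(ccc(O[Si](C)(C)C)c3CC=C(C)C)C2)c1O[Si](C)(C)C
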